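**Assumptions.** Pentamethoxybenzene is taken as a purchasable catalogue arene. The target SMILES is read as 3,4-cis in both lactone rings, (3R,4S) in ring A (5,7-dioxygenated chromanone, unprimed locants) and (3'S,4'R) in ring B (5,6,7,8-tetraoxygenated chromanone, primed locants). The target carries eight phenolic oxygens, so the protected annulation product is an octamethyl ether. The catalyst enantiomers in steps 5 and 9 are assigned from the usual model for isothiourea-bound Z-enolates (electrophile enters anti to the catalyst's C2 phenyl group); this is a prediction, not a measured result.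

## Retrosynthetic overview

1. The target comes from octamethyl ether 18 by cleavage of all eight aryl methyl ethers.
2. Ring A is cut at C3–C4 and O1–C2. O1 sits on arene carbon C8a, ortho to C4a, which carries the diarylmethine C4, so O1–C8a–C4a–C4 is a masked ortho-quinone methide; C2–C3 is an acyl-ammonium enolate drawn from the CH2CO2H side chain on C3' of the ring B lactone.
3. Ring B lactone acid 11 is made one cycle earlier by the same type of annulation (ring B quinone methide plus a succinic half-ester). The two lactone rings are quasi-enantiomeric, so the opposite catalyst enantiomer is used there. Ring B forms first, ring A second.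
4. Both quinone methides are released by base from aryl(sulfonyl)methyl phenols, because a free benzhydrol would be acylated under the annulation conditions. The sulfones come from the benzhydrols (ring A: salicylaldehyde plus aryl Grignard; ring B: Friedel–Crafts ketone, ortho-demethylation, reduction).

Key step: step 9

## Route

Step 1
Reactants: 1 pentamethoxybenzene; 2 4-methoxybenzoyl chloride
Product: 3 (4-methoxyphenyl)(2,3,4,5,6-pentamethoxyphenyl)methanone
Conditions: AlCl3 (1.2 equiv), CH2Cl2, 0 °C
Reagents that add atoms: none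
Why: Friedel–Crafts acylation at the only free position of a very electron-rich arene, so there is no regiochemical question, and any ortho-demethylated material converges in step 2.

Step 2
Reactants: 3 (4-methoxyphenyl)(2,3,4,5,6-pentamethoxyphenyl)methanone
Product: 4 (2-hydroxy-3,4,5,6-tetramethoxyphenyl)(4-methoxyphenyl)methanone
Conditions: BCl3 (1.1 equiv), CH2Cl2, −78 to 0 °C; H2O
Reagents that add atoms: none
Why: Chelation-directed Lewis-acid dealkylation: boron bound to the ketone oxygen should cleave only a methyl ether ortho to the carbonyl, and the two ortho ethers are equivalent.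

Step 3
Reactants: 4 (2-hydroxy-3,4,5,6-tetramethoxyphenyl)(4-methoxyphenyl)methanone
Product: 5 racemic (2-hydroxy-3,4,5,6-tetramethoxyphenyl)(4-methoxyphenyl)methanol
Conditions: NaBH4 (excess), THF/MeOH, 0 °C to rt; pH 7 buffer
Reagents that add atoms: none
Why: Borohydride reduction of the diaryl ketone, kept cold and worked up neutral to avoid ionisation and over-reduction; the carbinol centre is racemic and later becomes the sp2 methide carbon.

Step 4
Reactants: 5 racemic (2-hydroxy-3,4,5,6-tetramethoxyphenyl)(4-methoxyphenyl)methanol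
Product: 6 racemic 2,3,4,5-tetramethoxy-6-[(4-methoxyphenyl)(4-methylbenzenesulfonyl)methyl]phenol
Conditions: p-TolSO2H (1.5 equiv, freshly liberated from its sodium salt), CH2Cl2, 0 °C to rt
Reagents that add atoms: p-toluenesulfinic acid, Cc1ccc(cc1)S(O)=O
Why: SN1-type sulfone formation: the acid ionises the doubly activated benzhydrol and the sulfinate is captured at sulfur, giving a storable phenol that releases the quinone methide with mild base.

Step 5
Reactants: 6 racemic 2,3,4,5-tetramethoxy-6-[(4-methoxyphenyl)(4-methylbenzenesulfonyl)methyl]phenol; 7 4-tert-butoxy-4-oxobutanoic acid (mono-tert-butyl succinate)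
Product: 10 tert-butyl 2-[(3R,4R)-5,6,7,8-tetramethoxy-4-(4-methoxyphenyl)-2-oxo-3,4-dihydro-2H-chromen-3-yl]acetate, via mixed pivalic anhydride 8 (not isolated), via ortho-quinone methide 9 (not isolated)
Conditions: 7, t-BuCOCl (1.2 equiv), iPr2NEt, CH2Cl2, 0 °C; separately 6, Cs2CO3, CH2Cl2, rt, filtered; combined with (2R,3S)-HyperBTM (10 mol%), iPr2NEt, 4 Å MS, −40 °C to rt
Reagents that add atoms: pivaloyl chloride, CC(C)(C)C(Cl)=O (its acyl group is carried only by 8 and leaves as pivalic acid)
Why: Isothiourea-catalysed Michael addition–lactonisation (formal [4+2]): the catalyst is acylated by 8, its Z-ammonium enolate adds to the methide carbon of 9 through the face not covered by the catalyst's C2 phenyl group (predicted to set C3 as R with the (2R,3S) catalyst), the endo-like approach known for such annulations should place the C4 aryl group cis to the side chain, and the phenoxide then closes the lactone and frees the catalyst.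

HyperBTM is 3-isopropyl-2-phenyl-3,4-dihydro-2H-benzo[4,5]thiazolo[3,2-a]pyrimidine.

Step 6
Reactants: 10 tert-butyl 2-[(3R,4R)-5,6,7,8-tetramethoxy-4-(4-methoxyphenyl)-2-oxo-3,4-dihydro-2H-chromen-3-yl]acetate
Product: 11 2-[(3R,4R)-5,6,7,8-tetramethoxy-4-(4-methoxyphenyl)-2-oxo-3,4-dihydro-2H-chromen-3-yl]acetic acid
Conditions: TFA/CH2Cl2 (1:4), 0 °C to rt; toluene co-evaporation
Reagents that add atoms: none
Why: Acidolysis of the tert-butyl ester (loss of isobutene) under conditions that neither enolise nor open the aryl lactone, so the cis configuration should be kept.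

Step 7
Reactants: 12 2-hydroxy-4,6-dimethoxybenzaldehyde; 13 4-methoxyphenylmagnesium bromide
Product: 14 racemic (2-hydroxy-4,6-dimethoxyphenyl)(4-methoxyphenyl)methanol
Conditions: 13 (2.3 equiv), THF, 0 °C to rt; aqueous NH4Cl
Reagents that add atoms: none
Why: Grignard addition to the aldehyde after the first equivalent has deprotonated the phenol; the substitution pattern of the ring A arene is fixed by the purchased salicylaldehyde, and the racemic carbinol centre is lost later.

Step 8
Reactants: 14 racemic (2-hydroxy-4,6-dimethoxyphenyl)(4-methoxyphenyl)methanol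
Product: 15 racemic 3,5-dimethoxy-2-[(4-methoxyphenyl)(4-methylbenzenesulfonyl)methyl]phenol
Conditions: p-TolSO2H (1.5 equiv), CH2Cl2, 0 °C to rt
Reagents that add atoms: p-toluenesulfinic acid, Cc1ccc(cc1)S(O)=O
Why: SN1-type sulfone formation as in step 4; the excess sulfinate should outrun self-condensation of the electron-rich benzhydrol.

Step 9
Reactants: 11 2-[(3R,4R)-5,6,7,8-tetramethoxy-4-(4-methoxyphenyl)-2-oxo-3,4-dihydro-2H-chromen-3-yl]acetic acid; 15 racemic 3,5-dimethoxy-2-[(4-methoxyphenyl)(4-methylbenzenesulfonyl)methyl]phenol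
Product: 18 (3R,4S)-5,7-dimethoxy-4-(4-methoxyphenyl)-3-[(3S,4R)-5,6,7,8-tetramethoxy-4-(4-methoxyphenyl)-2-oxo-3,4-dihydro-2H-chromen-3-yl]-3,4-dihydro-2H-chromen-2-one (octamethyl ether of the target), via mixed pivalic anhydride 16 (not isolated), via ortho-quinone methide 17 (not isolated)
Conditions: 11, t-BuCOCl (1.1 equiv), iPr2NEt, CH2Cl2, −20 °C; separately 15, Cs2CO3, CH2Cl2, rt, filtered; combined with (2S,3R)-HyperBTM (20 mol%), iPr2NEt, 4 Å MS, −40 to 0 °C
Reagents that add atoms: pivaloyl chloride, CC(C)(C)C(Cl)=O (its acyl group is carried only by 16 and leaves as pivalic acid)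
Why: The catalyst is acylated by 16 and the acyl isothiouronium is deprotonated only at the side-chain CH2 (far more acidic than the lactone C3'–H) to the Z-ammonium enolate, whose carbon adds to the methide carbon of 17 (bond C3–C4); the rearomatised phenoxide then attacks the acyl ammonium carbon (bond O1–C2) and frees the catalyst. The closest known reaction type is the isothiourea- or carbene-catalysed Michael addition–lactonisation of acid-derived enolates with ortho-quinone methides to cis-3,4-disubstituted dihydrocoumarins. Ring A closes by 6-exo-trig acyl substitution of the phenoxide on the acyl ammonium. C3 is catalyst-controlled: the pseudo-axial C2 phenyl group covers one enolate face and the quinone methide enters on the other, predicted to give 3R with the (2S,3R) catalyst, and the ring B centre should reinforce this (with C3'–H eclipsing the enolate oxygen, the bulky C4' side shields the same face, a matched pairing). C4 follows from relative topicity: the compact endo-like approach of Z-enolate and quinone methide should give the 3,4-cis lactone, that is 4S. The step needs enolisation at CH2 only (secured by acyl ammonium activation), no O-acylation of the sulfonyl phenol (secured by pre-forming 17 and filtering off the sulfinate), and no epimerisation of the kinetic cis ring B lactone (amine base at or below 0 °C).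

Step 10
Reactants: 18 octamethyl ether of the target
Product: 19 (3R,4S)-5,7-dihydroxy-4-(4-hydroxyphenyl)-3-[(3S,4R)-5,6,7,8-tetrahydroxy-4-(4-hydroxyphenyl)-2-oxo-3,4-dihydro-2H-chromen-3-yl]-3,4-dihydro-2H-chromen-2-one (CNP0064734.3)
Conditions: BBr3 (20 equiv), CH2Cl2, −78 °C to rt, argon; degassed ice-water with Na2S2O4, EtOAc; reversed-phase chromatography (0.1% HCO2H), no alcohol in the quench
Reagents that add atoms: none
Why: Lewis-acid cleavage of aryl methyl ethers (bromide attack on the methyl group of the boron-bound ether) with no base present, so the lactone alpha-centres should not epimerise; any lactone opened on the way re-closes on acidic aqueous work-up, and translactonisation within either fully hydroxylated ring is degenerate.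

## Compound list

1 | pentamethoxybenzene | COc1cc(OC)c(OC)c(OC)c1OC | starting material
2 | 4-methoxybenzoyl chloride | COc1ccc(cc1)C(Cl)=O | starting material
3 | (4-methoxyphenyl)(2,3,4,5,6-pentamethoxyphenyl)methanone | COc1ccc(cc1)C(=O)c1c(OC)c(OC)c(OC)c(OC)c1OC | intermediate
4 | (2-hydroxy-3,4,5,6-tetramethoxyphenyl)(4-methoxyphenyl)methanone | COc1ccc(cc1)C(=O)c1c(O)c(OC)c(OC)c(OC)c1OC | intermediate
5 | racemic (2-hydroxy-3,4,5,6-tetramethoxyphenyl)(4-methoxyphenyl)methanol | COc1ccc(cc1)C(O)c1c(O)c(OC)c(OC)c(OC)c1OC | intermediate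
6 | racemic 2,3,4,5-tetramethoxy-6-[(4-methoxyphenyl)(4-methylbenzenesulfonyl)methyl]phenol | COc1ccc(cc1)C(c1c(O)c(OC)c(OC)c(OC)c1OC)S(=O)(=O)c1ccc(C)cc1 | intermediate
7 | 4-tert-butoxy-4-oxobutanoic acid (mono-tert-butyl succinate) | CC(C)(C)OC(=O)CCC(O)=O | starting material
8 | 4-tert-butoxy-4-oxobutanoic pivalic anhydride | CC(C)(C)OC(=O)CCC(=O)OC(=O)C(C)(C)C | intermediate
9 | 2,3,4,5-tetramethoxy-6-[(4-methoxyphenyl)methylidene]cyclohexa-2,4-dien-1-one | COc1ccc(cc1)C=C1C(=O)C(OC)=C(OC)C(OC)=C1OC | intermediate
10 | tert-butyl 2-[(3R,4R)-5,6,7,8-tetramethoxy-4-(4-methoxyphenyl)-2-oxo-3,4-dihydro-2H-chromen-3-yl]acetate (3,4-cis) | CC(C)(C)OC(=O)C[C@H]1C(=O)Oc2c(OC)c(OC)c(OC)c(OC)c2[C@H]1c1ccc(OC)cc1 | intermediate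
11 | 2-[(3R,4R)-5,6,7,8-tetramethoxy-4-(4-methoxyphenyl)-2-oxo-3,4-dihydro-2H-chromen-3-yl]acetic acid (3,4-cis) | OC(=O)C[C@H]1C(=O)Oc2c(OC)c(OC)c(OC)c(OC)c2[C@H]1c1ccc(OC)cc1 | intermediate
12 | 2-hydroxy-4,6-dimethoxybenzaldehyde | COc1cc(O)c(C=O)c(OC)c1 | starting material
13 | 4-methoxyphenylmagnesium bromide | COc1ccc([Mg]Br)cc1 | starting material
14 | racemic (2-hydroxy-4,6-dimethoxyphenyl)(4-methoxyphenyl)methanol | COc1ccc(cc1)C(O)c1c(O)cc(OC)cc1OC | intermediate
15 | racemic 3,5-dimethoxy-2-[(4-methoxyphenyl)(4-methylbenzenesulfonyl)methyl]phenol | COc1ccc(cc1)C(c1c(O)cc(OC)cc1OC)S(=O)(=O)c1ccc(C)cc1 | intermediate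
16 | mixed pivalic anhydride of acid 11 | CC(C)(C)C(=O)OC(=O)C[C@H]1C(=O)Oc2c(OC)c(OC)c(OC)c(OC)c2[C@H]1c1ccc(OC)cc1 | intermediate
17 | 3,5-dimethoxy-6-[(4-methoxyphenyl)methylidene]cyclohexa-2,4-dien-1-one | COc1ccc(cc1)C=C1C(=O)C=C(OC)C=C1OC | intermediate
18 | (3R,4S)-5,7-dimethoxy-4-(4-methoxyphenyl)-3-[(3S,4R)-5,6,7,8-tetramethoxy-4-(4-methoxyphenyl)-2-oxo-3,4-dihydro-2H-chromen-3-yl]-3,4-dihydro-2H-chromen-2-one | O=C1Oc2cc(OC)cc(OC)c2[C@H](c2ccc(OC)cc2)[C@@H]1[C@H]1C(=O)Oc2c(OC)c(OC)c(OC)c(OC)c2[C@H]1c1ccc(OC)cc1 | intermediate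
19 | (3R,4S)-5,7-dihydroxy-4-(4-hydroxyphenyl)-3-[(3S,4R)-5,6,7,8-tetrahydroxy-4-(4-hydroxyphenyl)-2-oxo-3,4-dihydro-2H-chromen-3-yl]-3,4-dihydro-2H-chromen-2-one | O=C1Oc2cc(O)cc(O)c2[C@H](c2ccc(O)cc2)[C@@H]1[C@H]1C(=O)Oc2c(O)c(O)c(O)c(O)c2[C@H]1c1ccc(O)cc1 | target

## Step count and risks

Total steps: 10. Longest linear sequence: 8 steps (steps 1 to 6, then 9 and 10); steps 7 and 8 form the second branch.

**Step 9.** The enolate of an alkyl-substituted acyl ammonium may form slowly. The addition may then run with eroded facial or cis/trans selectivity, because the methide aryl group is flanked by the C5 methoxy group and the geometry of the quinone methide is less biased than in simpler cases. Slow turnover would also give time for epimerisation at C3'.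
Fallback (auxiliary control in place of catalyst control): it sets out from acid 11 and quinone methide source 15 and comes back at 18. Anhydride 16 (t-BuCOCl, Et3N, THF, −20 °C) is treated with (R)-4-benzyl-1,3-oxazolidin-2-one and LiCl to give the N-acyl oxazolidinone F1. Soft enolisation (TiCl4, iPr2NEt, CH2Cl2, −78 °C) gives the chelated chlorotitanium Z-enolate, to which the filtered solution of 17 is added. Attack anti to the benzyl group should give the open Michael adduct F2 with the 3R centre, the same face the ring B centre favours. Et3N with catalytic DMAP at rt then lets the phenol displace the auxiliary and close ring A to 18.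

**Step 5.** The same annulation without any substrate assistance may give low enantioselectivity or a trans lactone, and the unactivated succinate acyl ammonium may enolise poorly.
Fallback (cis set by syn-hydrogenation): it sets out from ketone 4 and comes back at 11. Perkin-type condensation of 4 with succinic anhydride (Et3N, 130 °C) should give the coumarin-3-acetic acid F3. Hydrogenation over palladium on carbon (Pd/C, H2 50 bar, AcOH, 60 °C) delivers both hydrogens to one face and should give the racemic cis acid F4. Preparative chromatography on a chiral stationary phase then separates the enantiomers to give 11.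

**Step 10.** Cleavage of the hindered ring B ethers may stall while prolonged exposure to HBr opens lactones or epimerises C3/C3', and the pentaoxygenated ring may oxidise in air during isolation.
Fallback (capture and release in place of direct isolation): it sets out from 18 and comes back at 19. After the BBr3 treatment and aqueous quench, the crude polyphenol is acetylated at once (Ac2O, pyridine, 0 °C) to the octaacetate F5, which is air-stable and can be chromatographed free of under-cleaved material. Hydrolysis with dilute HCl in aqueous MeCN under argon then releases 19, with any opened lactone re-closing under the acidic conditions.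

## Further compounds

F1 | step 9 | (R)-4-benzyl-3-{2-[(3R,4R)-5,6,7,8-tetramethoxy-4-(4-methoxyphenyl)-2-oxo-3,4-dihydro-2H-chromen-3-yl]acetyl}-1,3-oxazolidin-2-one | O=C(C[C@H]1C(=O)Oc2c(OC)c(OC)c(OC)c(OC)c2[C@H]1c1ccc(OC)cc1)N1[C@H](Cc2ccccc2)COC1=O
F2 | step 9 | open Michael adduct: (R)-4-benzyl-3-acyl-1,3-oxazolidin-2-one carrying the (2-hydroxy-4,6-dimethoxyphenyl)(4-methoxyphenyl)methyl group at the new C3 centre | Oc1cc(OC)cc(OC)c1[C@H](c1ccc(OC)cc1)[C@@H](C(=O)N1[C@H](Cc2ccccc2)COC1=O)[C@H]1C(=O)Oc2c(OC)c(OC)c(OC)c(OC)c2[C@H]1c1ccc(OC)cc1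
F3 | step 5 | 2-[5,6,7,8-tetramethoxy-4-(4-methoxyphenyl)-2-oxo-2H-chromen-3-yl]acetic acid | OC(=O)CC1=C(c2ccc(OC)cc2)c2c(OC)c(OC)c(OC)c(OC)c2OC1=O
F4 | step 5 | racemic cis-2-[5,6,7,8-tetramethoxy-4-(4-methoxyphenyl)-2-oxo-3,4-dihydro-2H-chromen-3-yl]acetic acid | OC(=O)C[C@H]1C(=O)Oc2c(OC)c(OC)c(OC)c(OC)c2[C@H]1c1ccc(OC)cc1.OC(=O)C[C@@H]1C(=O)Oc2c(OC)c(OC)c(OC)c(OC)c2[C@@H]1c1ccc(OC)cc1
F5 | step 10 | octaacetate of 19 | O=C1Oc2cc(OC(C)=O)cc(OC(C)=O)c2[C@H](c2ccc(OC(C)=O)cc2)[C@@H]1[C@H]1C(=O)Oc2c(OC(C)=O)c(OC(C)=O)c(OC(C)=O)c(OC(C)=O)c2[C@H]1c1ccc(OC(C)=O)cc1
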